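Remark (assumption): compounds 1, 2, 6, 11 and 16 are treated as purchasable, and (−)-MIB is taken to direct alkenyl transfer to the Si face of an aryl aldehyde, as it does for alkyl transfer; its enantiomer would be used if the sense were opposite.

## Analysis of the target

The target (18) is a 2′,4′-dihydroxy-6′-methoxychalcone: ring A carries an (E)-4-hydroxycinnamoyl group at C1′. Its ring carbon C3′, flanked by O2′ and O4′, is bonded to C3 of a 1,7-bis(4-hydroxyphenyl)hept-1-ene chain. No ring has to be built. The problem is one acyclic tertiary stereocentre, C3 (R), which bears H, ring A, the (E)-C1=C2 styryl unit and the C4–C7 chain to the second p-hydroxyphenyl ring. There is no second stereocentre to relay from. C3 is both benzylic to a phloroglucinol ring and allylic to a p-hydroxystyrene, so its obvious formation through an allyl or quinone-methide cation is inherently racemic. Ring A offers C3′, C5′ and three oxygens to any electrophile, so regiochemistry is a second problem. Sensitive groups are the five phenols, the 2′-hydroxychalcone (flavanone closure), the p-hydroxystyrene next to ortho phenols (acid-induced flavan closure) and two E-alkenes, which rule out hydrogenation and benzyl ethers. The feature exploited here is that the C3′–C3 bond, the adjacent C1=C2 double bond and O2′ on the neighbouring ring carbon together form an o-(1-alkyl-3-arylallyl)phenol, the retron of an aromatic Claisen rearrangement. The other ortho position of O2′, C1′, is already occupied by the acyl carbon.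

## Retrosynthetic reasoning

18 ⇒ 17. The last operation only removes three MOM ethers (O4′, the chalcone B-ring oxygen and the distal chain phenol). MOM is chosen because it survives organometallics, Mitsunobu conditions, heat and base, and is removed without hydrogenation.

17 ⇒ 15 + 16. The chalcone Cα=Cβ bond is cut by a Claisen–Schmidt condensation. It is placed after the thermal step so that the 2′-hydroxy-enone never sees high temperature. The basic medium also cleaves the pivalate of 15, so no separate deprotection is needed.

15 ⇒ 13 (via 14). This is the key disconnection: the C3′–C3 bond is cut and the C1=C2 double bond is shifted back, which gives the O2′–C1 allyl aryl ether 13. This turns a C–C stereocentre at a congested arene position into a C–O carbinol centre two atoms away, which is easy to set. The forward [3,3] shift must transfer chirality from C1 to C3, form the E-styrene and alkylate only C3′. The acetyl group at C1′ secures the last point, because O2′ then has a single open ortho position. An ether on O4′ was not considered because both of its ortho positions (C3′, C5′) are free.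

13 ⇒ 10 + 12. The O2′–C1 bond is cut to a phenol and a secondary allylic alcohol, joined by SN2 etherification with inversion. Phenol 12 comes from 11 by selective protection of the non-chelated O4′. The C1 aryl ring of 10 carries a pivalate rather than an ether so that the C1–O bond is not a quinone-methide precursor during etherification and rearrangement.

10 ⇒ 5 + 7. The C1–C2 bond is cut to an aryl aldehyde and an (E)-alkenyl metal. Syn-hydroboration of alkyne 5 (to 8) and boron-to-zinc exchange (to 9) fix the E geometry, and a catalytic asymmetric alkenylzinc addition sets the only stereocentre of the route from achiral pieces. Aldehyde 7 is the pivalate of 6.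

5 ⇒ 4 ⇒ 1 + 2 (via 3). The six-carbon alkyne arm is cut at the sp–sp3 bond (acetylide alkylation of 4) and at the aryl–CH2 bond (copper-catalysed coupling of Grignard reagent 3 with an excess of 2).

## Alternatives that were turned down

Alternative 1: Friedel–Crafts alkylation (the textbook and biomimetic cut of C3′–C3). Acid ionises the racemic allylic alcohol A1 in the presence of 11, or of the preformed chalcone, to give the C-alkylated ketone A2. It was turned down because the cation is a planar, delocalised vinylogous p-quinone methide, so the stereocentre forms without control. The cation has two electrophilic termini (C1 and C3) and the nucleophile has C3′, C5′ and oxygen sites. Under the same acid the ortho phenols of the product add to the protonated styrene. The step is short but leaves both the enantio- and the regiochemical problem unsolved, so a resolution would be needed.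

Alternative 2: Rhodium-catalysed asymmetric 1,4-addition, cutting C3′–C3 as aryl nucleophile plus enone β-carbon. Boronic acid A3 would add to dienone A4 to give ketone A5. It was turned down because a 2,6-dioxygenated arylboronic acid is hindered and protodeboronates easily, and because 1,6-addition competes on the dienone. The adduct also carries a C5 carbonyl that the target lacks, which would have to be removed in about three steps in the presence of the styrene. Ring A would still have to be acylated afterwards. The sequence is clearly longer than the chosen one.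

Alternative 3: Copper-mediated anti-SN2′ arylation. The picolinate A6 of alcohol 10 would react with the arylcopper reagent made from arene A7 to give A8, with 1,3-chirality transfer and no polar ether intermediate. It was turned down because the organometallic cannot carry the acetyl group. In A8 the most acidic C–H is the new stereogenic one, so directed lithiation for a later acylation would risk racemisation. The acyl group would have to come from electrophilic substitution on a MOM-protected arene or from halogenation and cross-coupling, at a cost of three to four extra steps and a stoichiometric hindered arylcopper. In the chosen route the acetyl group is instead used as the regiocontrol element.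

Key step: step 7

## Route

Step 1
Reactants: 1 1-bromo-4-(methoxymethoxy)benzene; 2 1,4-dibromobutane
Product: 4 1-(4-bromobutyl)-4-(methoxymethoxy)benzene, via aryl Grignard reagent 3 (not isolated)
Conditions: Mg, THF, rt → 40 °C; then added to 2 (3 equiv), Li2CuCl4 (3 mol%), THF, 0 °C → rt
Reagents that add atoms: none
Why: Copper-catalysed Grignard–alkyl bromide cross-coupling (Kochi type); the excess of 2 suppresses double arylation and the MOM ether is inert to Grignard and cuprate species.

Step 2
Reactants: 4 1-(4-bromobutyl)-4-(methoxymethoxy)benzene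
Product: 5 1-(hex-5-yn-1-yl)-4-(methoxymethoxy)benzene
Conditions: lithium acetylide–ethylenediamine complex, DMSO, 0 °C → rt
Reagents that add atoms: lithium acetylide ethylenediamine complex, [Li+].[C-]#C.NCCN
Why: SN2 alkylation of acetylide by an unhindered primary bromide in a dipolar aprotic solvent; no competing functionality is present.

Step 3
Reactants: 6 4-hydroxybenzaldehyde
Product: 7 4-formylphenyl 2,2-dimethylpropanoate
Conditions: PivCl, Et3N, DMAP (cat.), CH2Cl2, 0 °C → rt
Reagents that add atoms: pivaloyl chloride, CC(C)(C)C(=O)Cl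
Why: Phenol O-acylation; the pivalate makes the para oxygen a weak donor (so the later benzylic C–O bond resists heterolysis), should tolerate organozinc reagents, Mitsunobu conditions and heat, and is cleaved by the base of step 8.

Step 4
Reactants: 5 1-(hex-5-yn-1-yl)-4-(methoxymethoxy)benzene; 7 4-formylphenyl 2,2-dimethylpropanoate
Product: 10 4-[(1S,2E)-1-hydroxy-7-[4-(methoxymethoxy)phenyl]hept-2-en-1-yl]phenyl 2,2-dimethylpropanoate, via alkenylborane 8 (not isolated), via alkenylmethylzinc 9 (not isolated)
Conditions: Cy2BH (made in the flask from BH3·SMe2 and cyclohexene), toluene, 0 °C → rt; Me2Zn, −78 °C; (−)-MIB (5 mol%), then 7, −20 → 0 °C; aq. NH4Cl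
Reagents that add atoms: none
Why: Syn-hydroboration fixes the E-alkene, boron-to-zinc exchange gives the alkenylzinc, and amino-alcohol-catalysed asymmetric alkenylzinc addition to the aryl aldehyde should set C1 as S by Si-face transfer; organozinc reagents do not attack the pivalate or the MOM ether.

Step 5
Reactants: 11 1-(2,4-dihydroxy-6-methoxyphenyl)ethan-1-one
Product: 12 1-[2-hydroxy-6-methoxy-4-(methoxymethoxy)phenyl]ethan-1-one
Conditions: MOMCl (1.05 equiv), i-Pr2NEt, CH2Cl2, 0 °C
Reagents that add atoms: chloromethyl methyl ether, COCCl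
Why: Selective O-alkylation of the more acidic, non-chelated 4′-OH; the 2′-OH is held in a hydrogen bond to the acetyl group and should stay free.

Step 6
Reactants: 10 4-[(1S,2E)-1-hydroxy-7-[4-(methoxymethoxy)phenyl]hept-2-en-1-yl]phenyl 2,2-dimethylpropanoate; 12 1-[2-hydroxy-6-methoxy-4-(methoxymethoxy)phenyl]ethan-1-one
Product: 13 4-[(1R,2E)-1-[2-acetyl-3-methoxy-5-(methoxymethoxy)phenoxy]-7-[4-(methoxymethoxy)phenyl]hept-2-en-1-yl]phenyl 2,2-dimethylpropanoate
Conditions: PPh3, DIAD, toluene, 0 °C → rt; filtration through basic alumina
Reagents that add atoms: none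
Why: Mitsunobu etherification of an acidic ortho-acyl phenol; SN2 displacement of the alkoxyphosphonium inverts C1 (S → R), and the non-polar solvent together with the electron-poor pivaloyloxyaryl group should disfavour SN1 and SN2′ pathways.

Step 7
Reactants: 13 4-[(1R,2E)-1-[2-acetyl-3-methoxy-5-(methoxymethoxy)phenoxy]-7-[4-(methoxymethoxy)phenyl]hept-2-en-1-yl]phenyl 2,2-dimethylpropanoate
Product: 15 4-[(1E,3R)-3-[3-acetyl-2-hydroxy-4-methoxy-6-(methoxymethoxy)phenyl]-7-[4-(methoxymethoxy)phenyl]hept-1-en-1-yl]phenyl 2,2-dimethylpropanoate, via ortho-dienone 14 (not isolated)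
Conditions: PhNEt2 (degassed), 140 °C, sealed tube
Reagents that add atoms: none
Why: Thermal aromatic Claisen rearrangement, a concerted suprafacial [3,3] shift in which O2′–C1 breaks while C3′–C3 forms to give ortho-dienone 14, which enolises at once to phenol 15 (the new 2′-OH is hydrogen-bonded to the acetyl group). The closest known reaction type is the ortho-Claisen rearrangement of enantioenriched secondary (E)-allyl aryl ethers, which proceeds with 1,3-chirality transfer. No ring is closed in the product; the six atoms O2′–C2′–C3′···C3=C2–C1 pass through a chair-like array. C3 is controlled by the C1 carbinol centre: in the chair with the C1 aryl group equatorial, C3′ is delivered to the face of C3 from which oxygen departs at C1, so (R)-C1 with the E-alkene should give (R)-C3, and the same chair makes the new C1=C2 bond E; the C3′ centre of 14 is lost on enolisation. Regioselectivity is secured by the substrate, because of the two ortho positions of O2′ the carbon C1′ bears the acetyl group and cannot rearomatise, so only C3′ between O2′ and O4′ is alkylated. The step needs the concerted path to outrun C1–O heterolysis, and the weakly donating pivaloyloxy group on the C1 aryl ring and the non-polar, weakly basic medium are chosen for that. One operation thus forms the congested C3′–C3 bond, the stereocentre and the (E)-styrene.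

Step 8
Reactants: 15 4-[(1E,3R)-3-[3-acetyl-2-hydroxy-4-methoxy-6-(methoxymethoxy)phenyl]-7-[4-(methoxymethoxy)phenyl]hept-1-en-1-yl]phenyl 2,2-dimethylpropanoate; 16 4-(methoxymethoxy)benzaldehyde
Product: 17 (2E)-1-[2-hydroxy-3-[(1E,3R)-1-(4-hydroxyphenyl)-7-[4-(methoxymethoxy)phenyl]hept-1-en-3-yl]-6-methoxy-4-(methoxymethoxy)phenyl]-3-[4-(methoxymethoxy)phenyl]prop-2-en-1-one
Conditions: KOH (aq., 10 equiv), EtOH, rt → 40 °C; AcOH to pH 6
Reagents that add atoms: none
Why: Claisen–Schmidt condensation of a hindered 2′-hydroxyacetophenone with a non-enolisable aldehyde gives the E-enone; hydroxide cleaves the aryl pivalate in the same pot, and C3–H, now flanked by two phenoxide-bearing rings, should be too weakly acidic to epimerise.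

Step 9
Reactants: 17 (2E)-1-[2-hydroxy-3-[(1E,3R)-1-(4-hydroxyphenyl)-7-[4-(methoxymethoxy)phenyl]hept-1-en-3-yl]-6-methoxy-4-(methoxymethoxy)phenyl]-3-[4-(methoxymethoxy)phenyl]prop-2-en-1-one
Product: 18 (2E)-1-[3-[(1E,3R)-1,7-bis(4-hydroxyphenyl)hept-1-en-3-yl]-2,4-dihydroxy-6-methoxyphenyl]-3-(4-hydroxyphenyl)prop-2-en-1-one
Conditions: 3 M aq. HCl, MeOH–THF, rt
Reagents that add atoms: none
Why: Acid-catalysed acetal exchange removes the three aryl MOM ethers under dilute, cold conditions, which chalcones of this 2′-hydroxy-6′-methoxy type with acid-sensitive C3′ side chains are expected to tolerate; the stereocentre is not involved.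

## Compound list

1 | 1-bromo-4-(methoxymethoxy)benzene | COCOc1ccc(Br)cc1 | starting material
2 | 1,4-dibromobutane | BrCCCCBr | starting material
3 | [4-(methoxymethoxy)phenyl]magnesium bromide | COCOc1ccc([Mg]Br)cc1 | intermediate
4 | 1-(4-bromobutyl)-4-(methoxymethoxy)benzene | COCOc1ccc(CCCCBr)cc1 | intermediate
5 | 1-(hex-5-yn-1-yl)-4-(methoxymethoxy)benzene | C#CCCCCc1ccc(OCOC)cc1 | intermediate
6 | 4-hydroxybenzaldehyde | O=Cc1ccc(O)cc1 | starting material
7 | 4-formylphenyl 2,2-dimethylpropanoate | CC(C)(C)C(=O)Oc1ccc(C=O)cc1 | intermediate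
8 | dicyclohexyl[(1E)-6-[4-(methoxymethoxy)phenyl]hex-1-en-1-yl]borane | COCOc1ccc(CCCC/C=C/B(C2CCCCC2)C2CCCCC2)cc1 | intermediate
9 | methyl[(1E)-6-[4-(methoxymethoxy)phenyl]hex-1-en-1-yl]zinc | COCOc1ccc(CCCC/C=C/[Zn]C)cc1 | intermediate
10 | 4-[(1S,2E)-1-hydroxy-7-[4-(methoxymethoxy)phenyl]hept-2-en-1-yl]phenyl 2,2-dimethylpropanoate | O[C@H](c1ccc(OC(=O)C(C)(C)C)cc1)/C=C/CCCCc1ccc(OCOC)cc1 | intermediate
11 | 1-(2,4-dihydroxy-6-methoxyphenyl)ethan-1-one | CC(=O)c1c(O)cc(O)cc1OC | starting material
12 | 1-[2-hydroxy-6-methoxy-4-(methoxymethoxy)phenyl]ethan-1-one | CC(=O)c1c(O)cc(OCOC)cc1OC | intermediate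
13 | 4-[(1R,2E)-1-[2-acetyl-3-methoxy-5-(methoxymethoxy)phenoxy]-7-[4-(methoxymethoxy)phenyl]hept-2-en-1-yl]phenyl 2,2-dimethylpropanoate | CC(=O)c1c(O[C@@H](c2ccc(OC(=O)C(C)(C)C)cc2)/C=C/CCCCc2ccc(OCOC)cc2)cc(OCOC)cc1OC | intermediate
14 | 4-[(1E,3R)-3-[(1R)-3-acetyl-4-methoxy-6-(methoxymethoxy)-2-oxocyclohexa-3,5-dien-1-yl]-7-[4-(methoxymethoxy)phenyl]hept-1-en-1-yl]phenyl 2,2-dimethylpropanoate | CC(=O)C1=C(OC)C=C(OCOC)[C@@H]([C@H](CCCCc2ccc(OCOC)cc2)/C=C/c2ccc(OC(=O)C(C)(C)C)cc2)C1=O | intermediate
15 | 4-[(1E,3R)-3-[3-acetyl-2-hydroxy-4-methoxy-6-(methoxymethoxy)phenyl]-7-[4-(methoxymethoxy)phenyl]hept-1-en-1-yl]phenyl 2,2-dimethylpropanoate | CC(=O)c1c(O)c([C@@H](/C=C/c2ccc(OC(=O)C(C)(C)C)cc2)CCCCc2ccc(OCOC)cc2)c(OCOC)cc1OC | intermediate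
16 | 4-(methoxymethoxy)benzaldehyde | COCOc1ccc(C=O)cc1 | starting material
17 | (2E)-1-[2-hydroxy-3-[(1E,3R)-1-(4-hydroxyphenyl)-7-[4-(methoxymethoxy)phenyl]hept-1-en-3-yl]-6-methoxy-4-(methoxymethoxy)phenyl]-3-[4-(methoxymethoxy)phenyl]prop-2-en-1-one | COCOc1ccc(/C=C/C(=O)c2c(OC)cc(OCOC)c([C@@H](/C=C/c3ccc(O)cc3)CCCCc3ccc(OCOC)cc3)c2O)cc1 | intermediate
18 | (2E)-1-[3-[(1E,3R)-1,7-bis(4-hydroxyphenyl)hept-1-en-3-yl]-2,4-dihydroxy-6-methoxyphenyl]-3-(4-hydroxyphenyl)prop-2-en-1-one | COc1cc(O)c([C@@H](/C=C/c2ccc(O)cc2)CCCCc2ccc(O)cc2)c(O)c1C(=O)/C=C/c1ccc(O)cc1 | target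

## Step count and least certain steps

Total: 9 steps. Longest linear sequence: 7 steps (steps 1, 2, 4, 6, 7, 8, 9).

Step 7 (key step). The likely failure is heterolysis of the benzylic, allylic C1–O bond competing with the concerted shift. Ion-pair recombination or loss of the phenol with diene formation would erode chirality transfer and regiocontrol. If a higher temperature is needed, ene-type hydrogen shifts of the product could also set in. The fallback takes the benzylic carbinol out of the sigmatropic step and attaches the aryl group afterwards. It sets out from 5 and 12 and comes back at 17. Alkyne 5 is subjected to the protocol of step 4 with acetaldehyde in place of 7, which should give the methyl carbinol (2R,3E)-8-[4-(methoxymethoxy)phenyl]oct-3-en-2-ol F1. Mitsunobu etherification with 12 inverts it to the (S)-configured aryl ether F2. Its thermal Claisen rearrangement, the well-behaved non-benzylic case, should give the (R)-configured propenyl ketone F3. Cross-metathesis of F3 with 4-acetoxystyrene (Hoveyda–Grubbs II catalyst, benzoquinone additive, CH2Cl2, 40 °C) installs the aryl group and gives the aryl acetate F4. F4 is carried through the conditions of step 8, where the acetate is cleaved as the pivalate is, to give 17.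

Step 6. The likely failure is ionisation or SN2′ leakage at the doubly activated carbinol, with loss of configurational purity, together with elimination to a diene and low reactivity of the hydrogen-bonded, hindered phenol. The fallback forms the C–O bond at a propargylic carbinol, which ionises less readily and cannot undergo these allylic side reactions. It sets out from 5, 7 and 12 and comes back at 13. Catalytic asymmetric alkynylation of 7 with 5 (Me2Zn, ProPhenol ligand, toluene) gives the (R)-propargylic alcohol F5. Mitsunobu etherification with 12 gives the propargylic aryl ether F6 with inversion. Ruthenium-catalysed trans-hydrogenation ([Cp*Ru(cod)Cl], H2, CH2Cl2) converts the alkyne into the E-alkene of 13.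

Step 9. The likely failure is acid-promoted cyclisation of the free phenols onto the protonated p-hydroxystyrene (flavan formation) or onto the enone (flavanone formation), or ionisation of the C3′–C3 bond during the slow cleavage of three MOM ethers. The fallback removes the MOM groups before the chalcone and the electron-rich styrene exist. It sets out from 15 and comes back at 18. Treatment of 15 with HCl in MeOH at rt, where the styrene is still the deactivated pivaloyloxy type, gives the triphenol pivalate F7. F7 is condensed with unprotected 6 under classical conditions for hydroxychalcones (concentrated aq. KOH, EtOH, rt, extended time). The pivalate is cleaved in the same pot and 18 forms directly.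

Step 4. The likely failure is insufficient enantioselectivity of the alkenyl transfer or competing methyl transfer from zinc.

## Further compounds

F1 | step 7 | (2R,3E)-8-[4-(methoxymethoxy)phenyl]oct-3-en-2-ol | C[C@@H](O)/C=C/CCCCc1ccc(OCOC)cc1
F2 | step 7 | 1-[2-{[(2S,3E)-8-[4-(methoxymethoxy)phenyl]oct-3-en-2-yl]oxy}-6-methoxy-4-(methoxymethoxy)phenyl]ethan-1-one | CC(=O)c1c(O[C@@H](C)/C=C/CCCCc2ccc(OCOC)cc2)cc(OCOC)cc1OC
F3 | step 7 | 1-[2-hydroxy-6-methoxy-4-(methoxymethoxy)-3-[(2E,4R)-8-[4-(methoxymethoxy)phenyl]oct-2-en-4-yl]phenyl]ethan-1-one | CC(=O)c1c(O)c([C@@H](/C=C/C)CCCCc2ccc(OCOC)cc2)c(OCOC)cc1OC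
F4 | step 7 | 4-[(1E,3R)-3-[3-acetyl-2-hydroxy-4-methoxy-6-(methoxymethoxy)phenyl]-7-[4-(methoxymethoxy)phenyl]hept-1-en-1-yl]phenyl acetate | CC(=O)c1c(O)c([C@@H](/C=C/c2ccc(OC(C)=O)cc2)CCCCc2ccc(OCOC)cc2)c(OCOC)cc1OC
F5 | step 6 | 4-[(1R)-1-hydroxy-7-[4-(methoxymethoxy)phenyl]hept-2-yn-1-yl]phenyl 2,2-dimethylpropanoate | O[C@H](c1ccc(OC(=O)C(C)(C)C)cc1)C#CCCCCc1ccc(OCOC)cc1
F6 | step 6 | 4-[(1S)-1-[2-acetyl-3-methoxy-5-(methoxymethoxy)phenoxy]-7-[4-(methoxymethoxy)phenyl]hept-2-yn-1-yl]phenyl 2,2-dimethylpropanoate | CC(=O)c1c(O[C@@H](c2ccc(OC(=O)C(C)(C)C)cc2)C#CCCCCc2ccc(OCOC)cc2)cc(OCOC)cc1OC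
F7 | step 9 | 4-[(1E,3R)-3-(3-acetyl-2,6-dihydroxy-4-methoxyphenyl)-7-(4-hydroxyphenyl)hept-1-en-1-yl]phenyl 2,2-dimethylpropanoate | CC(=O)c1c(O)c([C@@H](/C=C/c2ccc(OC(=O)C(C)(C)C)cc2)CCCCc2ccc(O)cc2)c(O)cc1OC
A1 | alternative 1 | rac-(1E)-1,7-bis(4-hydroxyphenyl)hept-1-en-3-ol | OC(/C=C/c1ccc(O)cc1)CCCCc1ccc(O)cc1
A2 | alternative 1 | rac-1-[3-[(1E)-1,7-bis(4-hydroxyphenyl)hept-1-en-3-yl]-2,4-dihydroxy-6-methoxyphenyl]ethan-1-one | CC(=O)c1c(O)c(C(/C=C/c2ccc(O)cc2)CCCCc2ccc(O)cc2)c(O)cc1OC
A3 | alternative 2 | [4-methoxy-2,6-bis(methoxymethoxy)phenyl]boronic acid | COCOc1cc(OC)cc(OCOC)c1B(O)O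
A4 | alternative 2 | (4E,6E)-1,7-bis[4-(methoxymethoxy)phenyl]hepta-4,6-dien-3-one | COCOc1ccc(CCC(=O)/C=C/C=C/c2ccc(OCOC)cc2)cc1
A5 | alternative 2 | (5R,6E)-5-[4-methoxy-2,6-bis(methoxymethoxy)phenyl]-1,7-bis[4-(methoxymethoxy)phenyl]hept-6-en-3-one | COCOc1cc(OC)cc(OCOC)c1[C@@H](/C=C/c1ccc(OCOC)cc1)CC(=O)CCc1ccc(OCOC)cc1
A6 | alternative 3 | (1S,2E)-1-[4-(2,2-dimethylpropanoyloxy)phenyl]-7-[4-(methoxymethoxy)phenyl]hept-2-en-1-yl pyridine-2-carboxylate | O=C(O[C@H](c1ccc(OC(=O)C(C)(C)C)cc1)/C=C/CCCCc1ccc(OCOC)cc1)c1ccccn1
A7 | alternative 3 | 1-methoxy-3,5-bis(methoxymethoxy)benzene | COCOc1cc(OC)cc(OCOC)c1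
A8 | alternative 3 | 4-[(1E,3R)-3-[4-methoxy-2,6-bis(methoxymethoxy)phenyl]-7-[4-(methoxymethoxy)phenyl]hept-1-en-1-yl]phenyl 2,2-dimethylpropanoate | COCOc1cc(OC)cc(OCOC)c1[C@@H](/C=C/c1ccc(OC(=O)C(C)(C)C)cc1)CCCCc1ccc(OCOC)cc1
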